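**Retrosynthetic overview**
1. Feature: ring A (atoms labelled C1 acetyl-bearing, C2, C3, C4, C5 bridge-bearing, C6 ketone) holds the only stereocentre, the quaternary C3, which carries methyl, prenyl and the two carbonyl-level ring carbons C2 and C4; this is an α-quaternary aldol pattern whose two oxidised arms must be told apart.
2. The C5–CH2–aryl bond is cut to ring A trione 19 and the Mannich base 22 of prenylated ring B (ortho-quinone methide addition); ring B is bought as the arene.
3. Ring A, the only ring that is built, closes last at C1–C2 by Dieckmann condensation of triketo ester 18; its C4–C5 bond comes from an aldol of the acetylacetone dianion with formyl ester 14.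
4. C3 and the C2–C3 bond come from the anti 1,2-shift of the siloxymethyl group in epoxy silyl ether 8, giving aldehyde 9 (CHO = C4, CH2OSi = C2); the silyl arm is raised to the methyl ester before the aldol while the aldehyde rests as its dimethyl acetal, so that no free hydroxy polyketone is ever handled.
5. 8 comes from Sharpless epoxidation of (E)-dienol 6, itself made by methylalumination of the skipped enyne 3 from prenyl bromide and ethynylmagnesium bromide.

Key step: step 5

Assumption: the enol tautomers of the ring A trione interconvert freely, so 19 and 23 are written in the tautomer of the target drawing and their descriptors refer to that drawing; names in the compound list use IUPAC locants, the text uses the ring A labels C1–C6 defined above.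

**Route**

Step 1
Reactants: 1 prenyl bromide (1-bromo-3-methylbut-2-ene); 2 ethynylmagnesium bromide (excess)
Product: 3 5-methylhex-4-en-1-yne
Conditions: CuCl (5 mol %), THF, 0 °C → rt; careful fractional distillation
Reagents that add atoms: none
Why: Copper-catalysed SN2 coupling of an allylic bromide with an alkynyl Grignard reagent should join the acetylide to the unhindered CH2 terminus of the prenyl unit, and the excess of 2 suppresses double allylation of acetylene.

Step 2
Reactants: 3 5-methylhex-4-en-1-yne
Product: 6 (E)-3,6-dimethylhepta-2,5-dien-1-ol, via alkenyl(dimethyl)alane 4 (not isolated), via lithium butyl alanate 5 (not isolated)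
Conditions: AlMe3 (2 equiv), Cp2ZrCl2 (0.25 equiv), CH2Cl2, 0 °C → rt; then n-BuLi, THF, −78 → 0 °C; (CH2O)n, rt; aq. HCl work-up
Reagents that add atoms: trimethylaluminium, C[Al](C)C; paraformaldehyde (as formaldehyde), C=O
Why: Negishi carboalumination adds methyl and aluminium syn across the terminal alkyne with aluminium on the terminal carbon, and the ate complex is hydroxymethylated by formaldehyde with retention, which fixes the (E)-trisubstituted alkene.

Step 3
Reactants: 6 (E)-3,6-dimethylhepta-2,5-dien-1-ol
Product: 7 [(2S,3S)-3-methyl-3-(3-methylbut-2-en-1-yl)oxiran-2-yl]methanol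
Conditions: Ti(Oi-Pr)4 (10 mol %), L-(+)-diethyl tartrate (12 mol %), t-BuOOH (2 equiv, in decane), 4 Å MS, CH2Cl2, −20 °C
Reagents that add atoms: tert-butyl hydroperoxide, CC(C)(C)OO
Why: Sharpless asymmetric epoxidation delivers oxygen only to the alkene of the titanium-bound allylic alcohol, leaving the remote prenyl alkene alone, and L-(+)-tartrate on the (E)-alkene sets both epoxide centres as (2S,3S), as in the geraniol case.

Step 4
Reactants: 7 [(2S,3S)-3-methyl-3-(3-methylbut-2-en-1-yl)oxiran-2-yl]methanol
Product: 8 tert-butyldimethylsilyl ether of 7, (2S,3S)-2,3-epoxy-3,6-dimethylhept-5-en-1-ol TBS ether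
Conditions: TBSCl, imidazole, DMF, 0 °C → rt
Reagents that add atoms: tert-butyldimethylsilyl chloride, CC(C)(C)[Si](C)(C)Cl
Why: Imidazole-mediated silylation of the primary alcohol is routine and leaves the epoxide and both stereocentres untouched.

Step 5
Reactants: 8 (2S,3S)-2,3-epoxy-3,6-dimethylhept-5-en-1-ol TBS ether
Product: 9 (S)-2-[(tert-butyldimethylsilyloxy)methyl]-2,5-dimethylhex-4-enal
Conditions: MeAl(OAr)2 (Ar = 4-bromo-2,6-di-tert-butylphenyl; 2 equiv, prepared beforehand from AlMe3 and ArOH), CH2Cl2, −78 °C; aqueous work-up
Reagents that add atoms: none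
Why: The bulky, oxophilic aluminium bis(aryloxide) binds the epoxide oxygen, the bond from oxygen to the tertiary carbon (future C3) ionises, and the siloxymethyl carbon (future C2) shifts to it on the face opposite the departing oxygen while the carbon it leaves becomes the aldehyde (future C4). This is the organoaluminium-promoted semipinacol rearrangement of 2,3-epoxy silyl ethers to β-siloxy aldehydes, which is established for trisubstituted epoxides that give α-quaternary aldehydes. One skeletal bond (C2–C3 of ring A) forms and no ring closes. The new quaternary centre is controlled by the substrate: the anti shift inverts the (3S) carbon of 8, set in step 3 by the (E)-geometry and the tartrate, and gives (S)-9 with CH2OSi where C2 and CHO where C4 of the target must lie. The step needs siloxymethyl rather than hydride migration and no capture of the developing cation by the homoallylic prenyl alkene or by the silyl ether oxygen. The bulk of the aryloxide ligands (which favours the alkyl shift in this reagent class), ionisation at the tertiary carbon, the concerted timing at −78 °C and the bulky silyl group that keeps its oxygen off aluminium should secure this.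

Step 6
Reactants: 9 (S)-2-[(tert-butyldimethylsilyloxy)methyl]-2,5-dimethylhex-4-enal
Product: 10 (S)-2-(dimethoxymethyl)-2,5-dimethylhex-4-en-1-ol
Conditions: HC(OMe)3, camphorsulfonic acid (0.1 equiv), MeOH, 0 °C → rt
Reagents that add atoms: trimethyl orthoformate, COC(OC)OC; methanol, CO
Why: Acid-catalysed acetalisation with the orthoformate as water scavenger is fast, and the same acid in methanol then methanolyses the primary silyl ether, so the aldehyde is masked before the hydroxyl is freed and the non-enolisable quaternary centre is untouched.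

Step 7
Reactants: 10 (S)-2-(dimethoxymethyl)-2,5-dimethylhex-4-en-1-ol
Product: 11 (S)-2-(dimethoxymethyl)-2,5-dimethylhex-4-enal
Conditions: Dess–Martin periodinane (1.3 equiv), NaHCO3, CH2Cl2, 0 °C → rt
Reagents that add atoms: none
Why: Dess–Martin oxidation converts the neopentyl primary alcohol into the aldehyde under buffered conditions that keep the dimethyl acetal and the prenyl alkene intact.

Step 8
Reactants: 11 (S)-2-(dimethoxymethyl)-2,5-dimethylhex-4-enal
Product: 12 (R)-2-(dimethoxymethyl)-2,5-dimethylhex-4-enoic acid
Conditions: NaClO2, NaH2PO4, 2-methylbut-2-ene (excess), t-BuOH/H2O, 0 °C → rt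
Reagents that add atoms: sodium chlorite, [Na+].[O-]Cl=O
Why: Pinnick oxidation takes the non-enolisable aldehyde to the acid while the alkene scavenger removes hypochlorous acid before it can attack the prenyl group (the descriptor changes only because the priorities change).

Step 9
Reactants: 12 (R)-2-(dimethoxymethyl)-2,5-dimethylhex-4-enoic acid
Product: 13 methyl (R)-2-(dimethoxymethyl)-2,5-dimethylhex-4-enoate
Conditions: MeI, K2CO3, DMF, rt
Reagents that add atoms: iodomethane, CI
Why: O-Alkylation of the carboxylate is an SN2 reaction at iodomethane and therefore insensitive to the neopentyl hindrance of the acid, and the basic medium preserves the acetal.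

Step 10
Reactants: 13 methyl (R)-2-(dimethoxymethyl)-2,5-dimethylhex-4-enoate
Product: 14 methyl (R)-2-formyl-2,5-dimethylhex-4-enoate
Conditions: 1 M aq. HCl, THF, rt → 40 °C
Reagents that add atoms: water, O
Why: Dilute aqueous acid hydrolyses the dimethyl acetal without touching the methyl ester or the trisubstituted alkene, and the quaternary α-carbon has no hydrogen through which it could racemise.

Step 11
Reactants: 14 methyl (R)-2-formyl-2,5-dimethylhex-4-enoate; 15 acetylacetone (pentane-2,4-dione, 1.3 equiv)
Product: 17 methyl (2R)-3-hydroxy-2-methyl-2-(3-methylbut-2-en-1-yl)-5,7-dioxooctanoate (both C3 epimers), via dilithium acetylacetone dienolate 16 (not isolated)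
Conditions: 15, LiN(i-Pr)2 (2.1 equiv per 15), THF, −78 → 0 °C; then 14, −78 °C; sat. NH4Cl at −78 °C
Reagents that add atoms: none
Why: The β-diketone dianion reacts through its terminal, more basic carbon in an aldol addition to the aldehyde, which is far more electrophilic than the neopentyl ester at −78 °C; the new carbinol centre is of no consequence because it is oxidised in the next step.

Step 12
Reactants: 17 methyl (2R)-3-hydroxy-2-methyl-2-(3-methylbut-2-en-1-yl)-5,7-dioxooctanoate
Product: 18 methyl (R)-2-methyl-2-(3-methylbut-2-en-1-yl)-3,5,7-trioxooctanoate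
Conditions: Dess–Martin periodinane (1.2 equiv), CH2Cl2, 0 °C → rt; used directly
Reagents that add atoms: none
Why: Dess–Martin oxidation of a β-hydroxy ketone to the 1,3-dicarbonyl level is standard and non-acidic, which avoids cyclodehydration of the hydroxy diketone to a dihydropyranone; limiting the oxidant guards the diketone methylene.

Step 13
Reactants: 18 methyl (R)-2-methyl-2-(3-methylbut-2-en-1-yl)-3,5,7-trioxooctanoate
Product: 19 (4R)-2-acetyl-3,5-dihydroxy-4-methyl-4-(3-methylbut-2-en-1-yl)cyclohexa-2,5-dien-1-one (ring A)
Conditions: KOt-Bu (2.5 equiv), THF, 0 °C → rt; 1 M HCl work-up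
Reagents that add atoms: none
Why: In this Dieckmann (intramolecular Claisen) condensation the dienolate carbon C1, between the C6 and acetyl carbonyls, attacks the ester C2 in the only feasible six-membered closure; full enolisation of the C4/C6 diketone shields those carbonyls from retro-Claisen cleavage, the strongly acidic acyl trione anion is the thermodynamic sink, and C3 is not involved.

Step 14
Reactants: 20 2,4,6-trihydroxyacetophenone; 1 prenyl bromide (0.9 equiv)
Product: 21 1-[2,4,6-trihydroxy-3-(3-methylbut-2-en-1-yl)phenyl]ethanone
Conditions: DBU (1 equiv), THF, 0 °C → rt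
Reagents that add atoms: none
Why: C-Alkylation of the ambident phloroglucinol phenolate with an allylic bromide is the usual entry to mono-C-prenylated acylphloroglucinols, and sub-stoichiometric bromide limits the second prenylation.

Step 15
Reactants: 21 1-[2,4,6-trihydroxy-3-(3-methylbut-2-en-1-yl)phenyl]ethanone
Product: 22 1-{3-[(dimethylamino)methyl]-2,4,6-trihydroxy-5-(3-methylbut-2-en-1-yl)phenyl}ethanone
Conditions: CH2=NMe2+ I− (1.05 equiv), MeCN, 0 °C → rt; aq. NaHCO3 work-up
Reagents that add atoms: dimethylmethylideneammonium iodide, C=[N+](C)C.[I-]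
Why: Mannich aminomethylation with the preformed iminium salt can only take place at the single free position of the electron-rich ring B, so one regioisomer should result.

Step 16
Reactants: 19 ring A trione; 22 ring B Mannich base
Product: 23 (4R)-2-acetyl-6-{[3-acetyl-2,4,6-trihydroxy-5-(3-methylbut-2-en-1-yl)phenyl]methyl}-3,5-dihydroxy-4-methyl-4-(3-methylbut-2-en-1-yl)cyclohexa-2,5-dien-1-one (CNP0192978.1)
Conditions: 1,4-dioxane, 80 °C, argon; dilute acid work-up
Reagents that add atoms: none
Why: The acidic trione 19 protonates the benzylic amine of the phenolic Mannich base, loss of dimethylamine gives the ortho-quinone methide of ring B, and the enol carbon C5 of 19 (its only unsubstituted nucleophilic carbon) adds in a Michael reaction to form the methylene bridge without touching C3.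

**Compound list**
1 | prenyl bromide (1-bromo-3-methylbut-2-ene) | CC(C)=CCBr | starting material
2 | ethynylmagnesium bromide | C#C[Mg]Br | starting material
3 | 5-methylhex-4-en-1-yne | C#CCC=C(C)C | intermediate
4 | [(E)-2,5-dimethylhexa-1,4-dien-1-yl]dimethylalane | C[Al](C)/C=C(\C)CC=C(C)C | intermediate
5 | lithium butyl[(E)-2,5-dimethylhexa-1,4-dien-1-yl]dimethylalanate | [Li+].CCCC[Al-](C)(C)/C=C(\C)CC=C(C)C | intermediate
6 | (E)-3,6-dimethylhepta-2,5-dien-1-ol | OC/C=C(\C)CC=C(C)C | intermediate
7 | [(2S,3S)-3-methyl-3-(3-methylbut-2-en-1-yl)oxiran-2-yl]methanol | OC[C@@H]1O[C@@]1(C)CC=C(C)C | intermediate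
8 | (2S,3S)-2,3-epoxy-3,6-dimethylhept-5-en-1-ol tert-butyldimethylsilyl ether | CC(C)(C)[Si](C)(C)OC[C@@H]1O[C@@]1(C)CC=C(C)C | intermediate
9 | (S)-2-[(tert-butyldimethylsilyloxy)methyl]-2,5-dimethylhex-4-enal | CC(C)(C)[Si](C)(C)OC[C@](C)(CC=C(C)C)C=O | intermediate
10 | (S)-2-(dimethoxymethyl)-2,5-dimethylhex-4-en-1-ol | OC[C@](C)(CC=C(C)C)C(OC)OC | intermediate
11 | (S)-2-(dimethoxymethyl)-2,5-dimethylhex-4-enal | O=C[C@](C)(CC=C(C)C)C(OC)OC | intermediate
12 | (R)-2-(dimethoxymethyl)-2,5-dimethylhex-4-enoic acid | OC(=O)[C@](C)(CC=C(C)C)C(OC)OC | intermediate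
13 | methyl (R)-2-(dimethoxymethyl)-2,5-dimethylhex-4-enoate | COC(=O)[C@](C)(CC=C(C)C)C(OC)OC | intermediate
14 | methyl (R)-2-formyl-2,5-dimethylhex-4-enoate | COC(=O)[C@](C)(CC=C(C)C)C=O | intermediate
15 | acetylacetone (pentane-2,4-dione) | CC(=O)CC(C)=O | starting material
16 | dilithium dienolate of acetylacetone | C=C([O-])C=C(C)[O-].[Li+].[Li+] | intermediate
17 | methyl (2R)-3-hydroxy-2-methyl-2-(3-methylbut-2-en-1-yl)-5,7-dioxooctanoate (C3 epimers) | COC(=O)[C@](C)(CC=C(C)C)C(O)CC(=O)CC(C)=O | intermediate
18 | methyl (R)-2-methyl-2-(3-methylbut-2-en-1-yl)-3,5,7-trioxooctanoate | COC(=O)[C@](C)(CC=C(C)C)C(=O)CC(=O)CC(C)=O | intermediate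
19 | (4R)-2-acetyl-3,5-dihydroxy-4-methyl-4-(3-methylbut-2-en-1-yl)cyclohexa-2,5-dien-1-one | CC(=O)C1=C(O)[C@](C)(CC=C(C)C)C(O)=CC1=O | intermediate
20 | 2,4,6-trihydroxyacetophenone | CC(=O)c1c(O)cc(O)cc1O | starting material
21 | 1-[2,4,6-trihydroxy-3-(3-methylbut-2-en-1-yl)phenyl]ethanone | CC(=O)c1c(O)cc(O)c(CC=C(C)C)c1O | intermediate
22 | 1-{3-[(dimethylamino)methyl]-2,4,6-trihydroxy-5-(3-methylbut-2-en-1-yl)phenyl}ethanone | CC(=O)c1c(O)c(CN(C)C)c(O)c(CC=C(C)C)c1O | intermediate
23 | (4R)-2-acetyl-6-{[3-acetyl-2,4,6-trihydroxy-5-(3-methylbut-2-en-1-yl)phenyl]methyl}-3,5-dihydroxy-4-methyl-4-(3-methylbut-2-en-1-yl)cyclohexa-2,5-dien-1-one | CC(=O)C1=C(O)[C@](C)(CC=C(C)C)C(O)=C(Cc2c(O)c(CC=C(C)C)c(O)c(C(C)=O)c2O)C1=O | target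

**Step count**
Total: 16 steps. Longest linear sequence: 14 steps (steps 1–13 and 16); steps 14–15 form the ring B branch.

**Steps most likely to fail**

Step 5. What may go wrong: the homoallylic prenyl double bond may intercept the ionising tertiary centre (cyclopropylcarbinyl closure), or hydride may migrate in place of siloxymethyl, so that the aldehyde forms in poor amount or purity. The fallback sets out from 1, comes back at 14, and generates no cation next to the prenyl group. Compound 1 alkylates commercial dimethyl methylmalonate (NaH, THF) to give dimethyl 2-methyl-2-(3-methylbut-2-en-1-yl)propanedioate F1. Pig liver esterase in pH 7 phosphate buffer desymmetrises the prochiral diester to (R)-2-(methoxycarbonyl)-2,5-dimethylhex-4-enoic acid F2; the sense of the enzymatic hydrolysis is an assumption that has to be checked by correlation. The acid arm is reduced through its mixed anhydride (ClCO2Et, Et3N; then NaBH4) to methyl (R)-2-(hydroxymethyl)-2,5-dimethylhex-4-enoate F3, and Dess–Martin oxidation gives 14.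

Step 13. What may go wrong: the diketonate carbon may attack the neopentyl ester too slowly, so that O-acylation to an enol lactone or cleavage at the C4 ketone takes over. The fallback sets out from 12, comes back at 19, and forms the C1–C2 bond intermolecularly with a stronger acyl donor before closing the ring at C4–C5. Acid 12 is converted with 1-chloro-N,N,2-trimethylprop-1-en-1-amine into (R)-2-(dimethoxymethyl)-2,5-dimethylhex-4-enoyl chloride F4. This C-acylates the magnesium enolate of acetylacetone 15 (MgCl2, Et3N, MeCN) to give (5R)-3-acetyl-5-(dimethoxymethyl)-5,8-dimethylnon-7-ene-2,4-dione F5. Dilute aqueous HCl in THF unmasks (2R)-4-acetyl-2-methyl-2-(3-methylbut-2-en-1-yl)-3,5-dioxohexanal F6. Its dianion (LiN(i-Pr)2, THF, −78 °C) closes by intramolecular aldol of an acetyl methyl onto the aldehyde to (4R)-2-acetyl-3,5-dihydroxy-4-methyl-4-(3-methylbut-2-en-1-yl)cyclohex-2-en-1-one F7. Dess–Martin oxidation of the ring carbinol gives 19; either acetyl group of F5 leads to the same product.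

Step 16. What may go wrong: the quinone methide may form sluggishly, the methylene may be exchanged between the two halves on prolonged heating to give symmetrical dimers, or the bridged product may cyclodehydrate to a pyran. The fallback sets out from 19 (with 21), comes back at 23, and puts the electrophilic methylene on ring A instead. Compound 19 is aminomethylated at C5 with CH2=NMe2+ I− in MeCN to (4R)-2-acetyl-6-[(dimethylamino)methyl]-3,5-dihydroxy-4-methyl-4-(3-methylbut-2-en-1-yl)cyclohexa-2,5-dien-1-one F8. Gentle warming of this zwitterionic Mannich base with the free phloroglucinol 21 in dioxane releases the 5-methylene trione, which the unsubstituted ring carbon of 21 should capture to give 23.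

**Further compounds**
F1 | step 5 | dimethyl 2-methyl-2-(3-methylbut-2-en-1-yl)propanedioate | COC(=O)C(C)(CC=C(C)C)C(=O)OC
F2 | step 5 | (R)-2-(methoxycarbonyl)-2,5-dimethylhex-4-enoic acid | COC(=O)[C@](C)(CC=C(C)C)C(O)=O
F3 | step 5 | methyl (R)-2-(hydroxymethyl)-2,5-dimethylhex-4-enoate | COC(=O)[C@](C)(CC=C(C)C)CO
F4 | step 13 | (R)-2-(dimethoxymethyl)-2,5-dimethylhex-4-enoyl chloride | ClC(=O)[C@](C)(CC=C(C)C)C(OC)OC
F5 | step 13 | (5R)-3-acetyl-5-(dimethoxymethyl)-5,8-dimethylnon-7-ene-2,4-dione | CC(=O)C(C(C)=O)C(=O)[C@](C)(CC=C(C)C)C(OC)OC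
F6 | step 13 | (2R)-4-acetyl-2-methyl-2-(3-methylbut-2-en-1-yl)-3,5-dioxohexanal | CC(=O)C(C(C)=O)C(=O)[C@](C)(CC=C(C)C)C=O
F7 | step 13 | (4R)-2-acetyl-3,5-dihydroxy-4-methyl-4-(3-methylbut-2-en-1-yl)cyclohex-2-en-1-one (C5 epimers) | CC(=O)C1=C(O)[C@](C)(CC=C(C)C)C(O)CC1=O
F8 | step 16 | (4R)-2-acetyl-6-[(dimethylamino)methyl]-3,5-dihydroxy-4-methyl-4-(3-methylbut-2-en-1-yl)cyclohexa-2,5-dien-1-one | CC(=O)C1=C(O)[C@](C)(CC=C(C)C)C(O)=C(CN(C)C)C1=O
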